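## Retrosynthetic overview

1. The depsidone (seven-membered lactone) is opened first at the aryl ester C(=O)–O (lactonisation of seco acid 26), then at the diaryl ether C–O (Pd coupling of ring-A triflate 18 with ring-B phenol 10).
2. Enabling feature: the spiro carbon is an acylal carbon that carries both the oxane ring O and the lactone acyloxy O, and that ring O is bonded to the methyl-bearing CH. This O–C(OCOAr) array is the retron of a Criegee rearrangement of a 1-(arylmethyl)-2-methylcyclopentyl hydroperoxide placed ortho to the ring-B CO2H (22).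
3. Key event: a temporary seven-membered cyclic perester ionises, the CH(CH3) carbon shifts from C to O with retention (cyclopentane → oxane), and the tethered carboxylate returns to the oxocarbenium carbon (perester ring → six-membered lactone). The spiro centre is set by the anomeric effect.
4. The hydroperoxide comes from hydrogen-atom-transfer hydroperoxidation of a (5R)-5-methylcyclopentene. That ring is built from (R)-citronellal by Mitsunobu etherification, aromatic Claisen shift to the only free ortho carbon, and ring-closing metathesis.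
5. Ring order: cyclopentene (step 8) → oxane and isochromanone lactone together (step 17) → depsidone lactone (step 19). Both benzene rings are purchased.

Key step: step 17

Assumption: compounds 1, 4, 11 and 12 are taken as purchasable; the peroxide-bearing carbon of 21–23 is carried as an epimer mixture because it becomes planar in step 17.

## Route

Step 1
Reactants: 1 (R)-citronellal
Product: 2 (3R)-3,7-dimethyl-2-methylideneoct-6-enal
Conditions: 37% aq. CH2O, pyrrolidine (10 mol%), EtCO2H (10 mol%), i-PrOH, 45 °C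
Reagents that add atoms: formaldehyde, C=O
Why: Organocatalytic α-methylenation (enamine Mannich condensation then amine elimination) should install the 1,1-disubstituted alkene; the C3 stereocentre is not enolisable and is carried through unchanged.

Step 2
Reactants: 2 (3R)-3,7-dimethyl-2-methylideneoct-6-enal
Product: 3 (3R)-3,7-dimethyl-2-methylideneoct-6-en-1-ol
Conditions: NaBH4, CeCl3·7H2O, MeOH, 0 °C
Reagents that add atoms: none
Why: Luche reduction should give clean 1,2-reduction of the enal to the primary allylic alcohol without conjugate reduction.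

Step 3
Reactants: 4 5-bromo-2,4-dihydroxybenzaldehyde
Product: 5 2,4-bis(benzyloxy)-5-bromobenzaldehyde
Conditions: BnBr (2.4 equiv), K2CO3, DMF, 60 °C
Reagents that add atoms: benzyl bromide, BrCc1ccccc1
Why: Williamson etherification; warming in DMF should also alkylate the hydrogen-bonded ortho phenol.

Step 4
Reactants: 5 2,4-bis(benzyloxy)-5-bromobenzaldehyde
Product: 6 2,4-bis(benzyloxy)-5-(4,4,5,5-tetramethyl-1,3,2-dioxaborolan-2-yl)benzaldehyde
Conditions: B2pin2, PdCl2(dppf) (3 mol%), KOAc, 1,4-dioxane, 90 °C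
Reagents that add atoms: bis(pinacolato)diboron, CC1(C)OB(OC1(C)C)B1OC(C)(C)C(C)(C)O1
Why: Miyaura borylation of the aryl bromide; the aldehyde and benzyl ethers are inert to Pd(0)/KOAc.

Step 5
Reactants: 6 2,4-bis(benzyloxy)-5-(4,4,5,5-tetramethyl-1,3,2-dioxaborolan-2-yl)benzaldehyde
Product: 7 2,4-bis(benzyloxy)-5-hydroxybenzaldehyde
Conditions: 4-methylmorpholine N-oxide (3 equiv), CH2Cl2, 40 °C; aq. work-up
Reagents that add atoms: 4-methylmorpholine N-oxide, C[N+]1([O-])CCOCC1
Why: Amine N-oxide oxidation of the aryl boronate (1,2-aryl shift from B to O) should unmask the one free phenol without the Dakin cleavage that peroxide oxidants would risk on this electron-rich aldehyde.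

Step 6
Reactants: 7 2,4-bis(benzyloxy)-5-hydroxybenzaldehyde, 3 (3R)-3,7-dimethyl-2-methylideneoct-6-en-1-ol
Product: 8 2,4-bis(benzyloxy)-5-{[(3R)-3,7-dimethyl-2-methylideneoct-6-en-1-yl]oxy}benzaldehyde
Conditions: PPh3, DIAD, THF, 0 → 25 °C
Reagents that add atoms: none
Why: Mitsunobu etherification at the primary allylic carbon (SN2 at CH2); the adjacent stereocentre is not involved.

Step 7
Reactants: 8 2,4-bis(benzyloxy)-5-{[(3R)-3,7-dimethyl-2-methylideneoct-6-en-1-yl]oxy}benzaldehyde
Product: 9 4,6-bis(benzyloxy)-2-[(3R)-3,7-dimethyl-2-methylideneoct-6-en-1-yl]-3-hydroxybenzaldehyde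
Conditions: PhNEt2, 185 °C
Reagents that add atoms: none
Why: Aromatic Claisen rearrangement; the [3,3] shift can only reach the single free ortho carbon, and because the 2-substituted allyl unit has equivalent CH2 termini it delivers ArCH2–C(=CH2) and regenerates the phenol needed for step 14.

Step 8
Reactants: 9 4,6-bis(benzyloxy)-2-[(3R)-3,7-dimethyl-2-methylideneoct-6-en-1-yl]-3-hydroxybenzaldehyde
Product: 10 4,6-bis(benzyloxy)-3-hydroxy-2-{[(5R)-5-methylcyclopent-1-en-1-yl]methyl}benzaldehyde
Conditions: Grubbs II (5 mol%), 1,4-benzoquinone (10 mol%), CH2Cl2, 40 °C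
Reagents that add atoms: none
Why: Ring-closing metathesis of the 1,1-disubstituted alkene with the isopropylidene alkene should close the trisubstituted cyclopentene with loss of isobutene; benzoquinone suppresses Ru–H alkene migration that would endanger the allylic stereocentre.

Step 9
Reactants: 11 2,4-dimethoxy-6-methylbenzoic acid, 12 N-methoxy-N-methylhexanamide
Product: 14 2,4-dimethoxy-6-(2-oxoheptyl)benzoic acid, via dilithio benzylic dianion 13 (not isolated)
Conditions: LDA (3.2 equiv), THF, −78 → 0 °C; then 12, −78 °C; 1 M HCl work-up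
Reagents that add atoms: none
Why: Lateral lithiation of the o-toluic acid (carboxylate-stabilised benzylic anion) followed by Weinreb-amide acylation; the chelated tetrahedral adduct prevents over-addition.

Step 10
Reactants: 14 2,4-dimethoxy-6-(2-oxoheptyl)benzoic acid
Product: 15 2-hydroxy-4-methoxy-6-(2-oxoheptyl)benzoic acid
Conditions: BCl3 (2.2 equiv), CH2Cl2, −78 → 0 °C; H2O
Reagents that add atoms: none
Why: Chelation-controlled Lewis-acid demethylation should cleave only the methyl ether ortho to the carboxyl group; the para methyl ether cannot chelate and stays.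

Step 11
Reactants: 15 2-hydroxy-4-methoxy-6-(2-oxoheptyl)benzoic acid
Product: 16 benzyl 2-hydroxy-4-methoxy-6-(2-oxoheptyl)benzoate
Conditions: BnBr (1.05 equiv), KHCO3, DMF, 25 °C
Reagents that add atoms: benzyl bromide, BrCc1ccccc1
Why: Carboxylate O-alkylation; bicarbonate does not deprotonate the hydrogen-bonded salicylate phenol, so only the ester should form.

Step 12
Reactants: 16 benzyl 2-hydroxy-4-methoxy-6-(2-oxoheptyl)benzoate
Product: 17 benzyl 2-hydroxy-4-methoxy-6-[(2-pentyl-1,3-dioxolan-2-yl)methyl]benzoate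
Conditions: TMSOCH2CH2OTMS, TMSOTf (5 mol%), CH2Cl2, −78 → −20 °C; pyridine quench
Reagents that add atoms: 1,2-bis(trimethylsilyloxy)ethane, C[Si](C)(C)OCCO[Si](C)(C)C
Why: Noyori ketalisation under aprotic low-temperature conditions should mask the ketone without the protic acid and heat that would cyclodehydrate the keto ester to an isocoumarin.

Step 13
Reactants: 17 benzyl 2-hydroxy-4-methoxy-6-[(2-pentyl-1,3-dioxolan-2-yl)methyl]benzoate
Product: 18 benzyl 4-methoxy-2-[(2-pentyl-1,3-dioxolan-2-yl)methyl]-6-(trifluoromethylsulfonyloxy)benzoate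
Conditions: Tf2O, pyridine, CH2Cl2, 0 °C
Reagents that add atoms: trifluoromethanesulfonic anhydride, O=S(=O)(OS(=O)(=O)C(F)(F)F)C(F)(F)F
Why: Phenol triflation under pyridine buffering; the dioxolane and benzyl ester are stable to these conditions.

Step 14
Reactants: 10 4,6-bis(benzyloxy)-3-hydroxy-2-{[(5R)-5-methylcyclopent-1-en-1-yl]methyl}benzaldehyde, 18 benzyl 4-methoxy-2-[(2-pentyl-1,3-dioxolan-2-yl)methyl]-6-(trifluoromethylsulfonyloxy)benzoate
Product: 19 benzyl 2-[4,6-bis(benzyloxy)-3-formyl-2-{[(5R)-5-methylcyclopent-1-en-1-yl]methyl}phenoxy]-4-methoxy-6-[(2-pentyl-1,3-dioxolan-2-yl)methyl]benzoate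
Conditions: Pd(OAc)2 (5 mol%), t-BuXPhos (8 mol%), K3PO4, toluene, 100 °C
Reagents that add atoms: none
Why: Pd-catalysed diaryl ether synthesis (Buchwald–Hartwig C–O coupling); the electron-poor ortho-ester triflate favours oxidative addition and the bulky biaryl phosphine promotes C–O reductive elimination with the electron-rich hindered phenol.

Step 15
Reactants: 19 benzyl 2-[4,6-bis(benzyloxy)-3-formyl-2-{[(5R)-5-methylcyclopent-1-en-1-yl]methyl}phenoxy]-4-methoxy-6-[(2-pentyl-1,3-dioxolan-2-yl)methyl]benzoate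
Product: 20 2,4-bis(benzyloxy)-5-{2-(benzyloxycarbonyl)-5-methoxy-3-[(2-pentyl-1,3-dioxolan-2-yl)methyl]phenoxy}-6-{[(5R)-5-methylcyclopent-1-en-1-yl]methyl}benzoic acid
Conditions: NaClO2, NaH2PO4, 2-methyl-2-butene, t-BuOH/THF/H2O, 0 → 25 °C
Reagents that add atoms: sodium chlorite, [Na+].[O-]Cl=O
Why: Pinnick oxidation of the aryl aldehyde; the scavenger removes HOCl, so the cyclopentene and the electron-rich arenes should survive, and no phenol is free at this stage.

Step 16
Reactants: 20 2,4-bis(benzyloxy)-5-{2-(benzyloxycarbonyl)-5-methoxy-3-[(2-pentyl-1,3-dioxolan-2-yl)methyl]phenoxy}-6-{[(5R)-5-methylcyclopent-1-en-1-yl]methyl}benzoic acid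
Product: 22 2,4-bis(benzyloxy)-5-{2-(benzyloxycarbonyl)-5-methoxy-3-[(2-pentyl-1,3-dioxolan-2-yl)methyl]phenoxy}-6-{[(2R)-1-hydroperoxy-2-methylcyclopentyl]methyl}benzoic acid, via triethylsilyl peroxide 21 (not isolated)
Conditions: Co(thd)2 (10 mol%), O2 (1 atm), Et3SiH (3 equiv), ClCH2CH2Cl, 25 °C; then TBAF/AcOH (1:1), THF, 0 °C
Reagents that add atoms: dioxygen, O=O
Why: Mukaiyama–Isayama hydroperoxidation: cobalt hydride transfers H to the alkene CH, the tertiary radical is trapped by O2 (Markovnikov) without the hydride shifts a cation would allow, and buffered fluoride frees the hydroperoxide. The new peroxide carbon forms as both epimers, which is harmless, and the methyl stereocentre is untouched.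

Step 17
Reactants: 22 2,4-bis(benzyloxy)-5-{2-(benzyloxycarbonyl)-5-methoxy-3-[(2-pentyl-1,3-dioxolan-2-yl)methyl]phenoxy}-6-{[(2R)-1-hydroperoxy-2-methylcyclopentyl]methyl}benzoic acid
Product: 25 benzyl 2-{[(3S,6'R)-6,8-bis(benzyloxy)-6'-methyl-1-oxospiro[isochromane-3,2'-oxan]-5-yl]oxy}-4-methoxy-6-[(2-pentyl-1,3-dioxolan-2-yl)methyl]benzoate, via cyclic perester 23 (not isolated), via oxanylium carboxylate zwitterion 24 (not isolated)
Conditions: EDC·HCl (1.5 equiv), DMAP (10 mol%), CH2Cl2 (0.01 M), 0 °C; then (CF3)2CHOH, 25 °C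
Reagents that add atoms: none
Why: Proposed new method: the hydroperoxide is acylated intramolecularly by the carbodiimide-activated ortho carboxyl to give the seven-membered cyclic perester 23 (7-exo-trig acyl substitution), whose O–O bond should ionise in the polar medium with concerted 1,2-shift of a cyclopentane carbon from C to O, i.e. a Criegee rearrangement whose closest precedent is the conversion of tertiary cycloalkyl perbenzoates such as 9-decalyl perbenzoate into ring-expanded α-acyloxy cyclic ethers by internal return of the carboxylate. The shift turns the cyclopentane into the six-membered oxanylium ion 24 (ring expansion by oxygen insertion, not a cyclisation), and the tethered carboxylate then adds to the oxocarbenium carbon in a 6-exo-trig closure that forms the isochromanone lactone while the perester ring contracts from seven to six members. The migrating CH(CH3) carbon moves with retention, so its R configuration from citronellal becomes the 6'R centre, whereas the peroxide-bearing carbon becomes planar, so both epimers of 22 converge. The spiro centre is set by axial attack of the carboxylate on the half-chair oxanylium ion with the methyl group equatorial, which places the acyloxy oxygen axial (anomeric effect) and gives the 3S isomer, which is also the thermodynamic one reachable by acid equilibration. The step needs migration of CH(CH3) rather than of the ring CH2 or the benzylic CH2: the secondary carbon has the higher migratory aptitude (as in Baeyer–Villiger oxidation of 2-methylcyclopentanone), and the benzylic C–C bond is endocyclic in 23 and cannot align antiperiplanar to the O–O bond.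

Step 18
Reactants: 25 benzyl 2-{[(3S,6'R)-6,8-bis(benzyloxy)-6'-methyl-1-oxospiro[isochromane-3,2'-oxan]-5-yl]oxy}-4-methoxy-6-[(2-pentyl-1,3-dioxolan-2-yl)methyl]benzoate
Product: 26 2-{[(3S,6'R)-6,8-dihydroxy-6'-methyl-1-oxospiro[isochromane-3,2'-oxan]-5-yl]oxy}-4-methoxy-6-[(2-pentyl-1,3-dioxolan-2-yl)methyl]benzoic acid
Conditions: H2 (1 atm), 10% Pd/C, EtOAc, 25 °C
Reagents that add atoms: none
Why: Hydrogenolysis should remove both benzyl ethers and the benzyl ester in one operation; the acylal C–O bonds are not benzylic, and the dioxolane and diaryl ether are inert.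

Step 19
Reactants: 26 2-{[(3S,6'R)-6,8-dihydroxy-6'-methyl-1-oxospiro[isochromane-3,2'-oxan]-5-yl]oxy}-4-methoxy-6-[(2-pentyl-1,3-dioxolan-2-yl)methyl]benzoic acid
Product: 27 depsidone ketal (target with the side-chain ketone as its 1,3-dioxolane)
Conditions: EDC·HCl, DMAP, CH2Cl2 (0.005 M), 25 °C
Reagents that add atoms: none
Why: Steglich-type lactonisation to the seven-membered depsidone; only the phenol next to the diaryl ether oxygen can reach the activated acid, the other phenol is remote and hydrogen-bonded to the lactone carbonyl, and the ketal prevents enol-lactonisation of the activated acid to an isocoumarin.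

Step 20
Reactants: 27 depsidone ketal
Product: 28 CNP0301127.1 (target)
Conditions: 1 M aq. HCl/THF (1:3), 25 °C
Reagents that add atoms: water, O
Why: Mild acid hydrolysis of the dioxolane should release the ketone; the spiro acylal already has the anomerically favoured (thermodynamic) configuration, so any reversible opening recloses to the same isomer.

## Compound list

1 | (R)-citronellal, (3R)-3,7-dimethyloct-6-enal | O=CC[C@H](C)CCC=C(C)C | starting material
2 | (3R)-3,7-dimethyl-2-methylideneoct-6-enal | O=CC(=C)[C@H](C)CCC=C(C)C | intermediate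
3 | (3R)-3,7-dimethyl-2-methylideneoct-6-en-1-ol | OCC(=C)[C@H](C)CCC=C(C)C | intermediate
4 | 5-bromo-2,4-dihydroxybenzaldehyde | O=Cc1cc(Br)c(O)cc1O | starting material
5 | 2,4-bis(benzyloxy)-5-bromobenzaldehyde | O=Cc1cc(Br)c(OCc2ccccc2)cc1OCc1ccccc1 | intermediate
6 | 2,4-bis(benzyloxy)-5-(4,4,5,5-tetramethyl-1,3,2-dioxaborolan-2-yl)benzaldehyde | O=Cc1cc(B2OC(C)(C)C(C)(C)O2)c(OCc2ccccc2)cc1OCc1ccccc1 | intermediate
7 | 2,4-bis(benzyloxy)-5-hydroxybenzaldehyde | O=Cc1cc(O)c(OCc2ccccc2)cc1OCc1ccccc1 | intermediate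
8 | 2,4-bis(benzyloxy)-5-{[(3R)-3,7-dimethyl-2-methylideneoct-6-en-1-yl]oxy}benzaldehyde | O=Cc1cc(OCC(=C)[C@H](C)CCC=C(C)C)c(OCc2ccccc2)cc1OCc1ccccc1 | intermediate
9 | 4,6-bis(benzyloxy)-2-[(3R)-3,7-dimethyl-2-methylideneoct-6-en-1-yl]-3-hydroxybenzaldehyde | O=Cc1c(CC(=C)[C@H](C)CCC=C(C)C)c(O)c(OCc2ccccc2)cc1OCc1ccccc1 | intermediate
10 | 4,6-bis(benzyloxy)-3-hydroxy-2-{[(5R)-5-methylcyclopent-1-en-1-yl]methyl}benzaldehyde | O=Cc1c(CC2=CCC[C@H]2C)c(O)c(OCc2ccccc2)cc1OCc1ccccc1 | intermediate
11 | 2,4-dimethoxy-6-methylbenzoic acid | COc1cc(C)c(C(=O)O)c(OC)c1 | starting material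
12 | N-methoxy-N-methylhexanamide | CCCCCC(=O)N(C)OC | starting material
13 | lithium 2-(lithiomethyl)-4,6-dimethoxybenzoate (dilithio benzylic dianion) | [Li]Cc1cc(OC)cc(OC)c1C(=O)O[Li] | intermediate (not isolated)
14 | 2,4-dimethoxy-6-(2-oxoheptyl)benzoic acid | CCCCCC(=O)Cc1cc(OC)cc(OC)c1C(=O)O | intermediate
15 | 2-hydroxy-4-methoxy-6-(2-oxoheptyl)benzoic acid | CCCCCC(=O)Cc1cc(OC)cc(O)c1C(=O)O | intermediate
16 | benzyl 2-hydroxy-4-methoxy-6-(2-oxoheptyl)benzoate | CCCCCC(=O)Cc1cc(OC)cc(O)c1C(=O)OCc1ccccc1 | intermediate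
17 | benzyl 2-hydroxy-4-methoxy-6-[(2-pentyl-1,3-dioxolan-2-yl)methyl]benzoate | CCCCCC1(Cc2cc(OC)cc(O)c2C(=O)OCc2ccccc2)OCCO1 | intermediate
18 | benzyl 4-methoxy-2-[(2-pentyl-1,3-dioxolan-2-yl)methyl]-6-(trifluoromethylsulfonyloxy)benzoate | CCCCCC1(Cc2cc(OC)cc(OS(=O)(=O)C(F)(F)F)c2C(=O)OCc2ccccc2)OCCO1 | intermediate
19 | benzyl 2-[4,6-bis(benzyloxy)-3-formyl-2-{[(5R)-5-methylcyclopent-1-en-1-yl]methyl}phenoxy]-4-methoxy-6-[(2-pentyl-1,3-dioxolan-2-yl)methyl]benzoate | CCCCCC1(Cc2cc(OC)cc(Oc3c(CC4=CCC[C@H]4C)c(C=O)c(OCc4ccccc4)cc3OCc3ccccc3)c2C(=O)OCc2ccccc2)OCCO1 | intermediate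
20 | 2,4-bis(benzyloxy)-5-{2-(benzyloxycarbonyl)-5-methoxy-3-[(2-pentyl-1,3-dioxolan-2-yl)methyl]phenoxy}-6-{[(5R)-5-methylcyclopent-1-en-1-yl]methyl}benzoic acid | CCCCCC1(Cc2cc(OC)cc(Oc3c(CC4=CCC[C@H]4C)c(C(=O)O)c(OCc4ccccc4)cc3OCc3ccccc3)c2C(=O)OCc2ccccc2)OCCO1 | intermediate
21 | triethylsilyl peroxide of 22 (epimers at the peroxide carbon, 2R methyl carbon) | CCCCCC1(Cc2cc(OC)cc(Oc3c(CC4(OO[Si](CC)(CC)CC)CCC[C@H]4C)c(C(=O)O)c(OCc4ccccc4)cc3OCc3ccccc3)c2C(=O)OCc2ccccc2)OCCO1 | intermediate (not isolated)
22 | 2,4-bis(benzyloxy)-5-{2-(benzyloxycarbonyl)-5-methoxy-3-[(2-pentyl-1,3-dioxolan-2-yl)methyl]phenoxy}-6-{[(2R)-1-hydroperoxy-2-methylcyclopentyl]methyl}benzoic acid (epimers at C-1 of the cyclopentane) | CCCCCC1(Cc2cc(OC)cc(Oc3c(CC4(OO)CCC[C@H]4C)c(C(=O)O)c(OCc4ccccc4)cc3OCc3ccccc3)c2C(=O)OCc2ccccc2)OCCO1 | intermediate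
23 | cyclic perester: 2,3-benzodioxepin-1-one spiro-fused at C-4 to (2R)-2-methylcyclopentane, carrying the ring-A aryloxy group and two benzyloxy groups | CCCCCC1(Cc2cc(OC)cc(Oc3c4c(C(=O)OOC5(CCC[C@H]5C)C4)c(OCc4ccccc4)cc3OCc3ccccc3)c2C(=O)OCc2ccccc2)OCCO1 | intermediate (not isolated)
24 | zwitterion: (6R)-6-methyl-3,4,5,6-tetrahydro-2H-pyrylium (oxanylium) ion bearing at C-2 the CH2 of the ring-B benzoate (carboxylate form) | CCCCCC1(Cc2cc(OC)cc(Oc3c(CC4=[O+][C@H](C)CCC4)c(C(=O)[O-])c(OCc4ccccc4)cc3OCc3ccccc3)c2C(=O)OCc2ccccc2)OCCO1 | intermediate (not isolated)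
25 | benzyl 2-{[(3S,6'R)-6,8-bis(benzyloxy)-6'-methyl-1-oxospiro[isochromane-3,2'-oxan]-5-yl]oxy}-4-methoxy-6-[(2-pentyl-1,3-dioxolan-2-yl)methyl]benzoate | CCCCCC1(Cc2cc(OC)cc(Oc3c(OCc4ccccc4)cc(OCc4ccccc4)c4c3C[C@]3(CCC[C@@H](C)O3)OC4=O)c2C(=O)OCc2ccccc2)OCCO1 | intermediate
26 | 2-{[(3S,6'R)-6,8-dihydroxy-6'-methyl-1-oxospiro[isochromane-3,2'-oxan]-5-yl]oxy}-4-methoxy-6-[(2-pentyl-1,3-dioxolan-2-yl)methyl]benzoic acid | CCCCCC1(Cc2cc(OC)cc(Oc3c(O)cc(O)c4c3C[C@]3(CCC[C@@H](C)O3)OC4=O)c2C(=O)O)OCCO1 | intermediate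
27 | depsidone ketal: target with the 2-oxoheptyl ketone as its 1,3-dioxolane (spiro S, methyl carbon R) | CCCCCC1(Cc2cc(OC)cc3c2C(=O)Oc2cc(O)c4c(c2O3)C[C@]2(CCC[C@@H](C)O2)OC4=O)OCCO1 | intermediate
28 | CNP0301127.1 | CCCCCC(=O)Cc1cc(OC)cc2c1C(=O)Oc1cc(O)c3c(c1O2)C[C@]1(CCC[C@@H](C)O1)OC3=O | target

## Step count, risks and fallbacks

Total steps: 20. Longest linear sequence: 13 steps (4 → 28; steps 3–8 and 14–20).

Most likely to fail, step 17 (proposed new method): the ionisation could shift the wrong carbon (ring CH2 or benzylic CH2), the O–O bond could cleave homolytically, or the strained seven-membered perester could fail to close and give oligomeric peresters instead. The fallback uses the classical intermolecular Criegee rearrangement and sets out from hydroperoxy acid 22. Treatment with trifluoroacetic anhydride and pyridine in CH2Cl2 at −20 → 0 °C forms the peroxy trifluoroacetate, a substrate class known to rearrange at low temperature to the ring-expanded α-acyloxy cyclic ether. Mild aqueous NaHCO3 hydrolysis should then give the open δ-hydroxy ketone acid F1. Camphorsulfonic acid with 4 Å molecular sieves in CH2Cl2 closes the spiro acylal by dehydrative spirolactonisation under thermodynamic control, and the route is rejoined at 25.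

Second, step 14: C–O reductive elimination may be slow with two ortho-substituted partners, and the phenoxide may attack the triflate at sulfur (sulfonyl transfer) instead. The fallback reverses the electronic roles and sets out from triflate 18. Pd-catalysed borylation with tetrahydroxydiboron (XPhos-Pd precatalyst, KOAc, EtOH, 80 °C) should give the arylboronic acid F2. Chan–Lam–Evans coupling of F2 with phenol 10 (Cu(OAc)2, pyridine, 4 Å molecular sieves, air, CH2Cl2, 25 °C) returns to 19.

Third, step 10: the Lewis acid may cyclodehydrate the γ-keto acid to an enol lactone before or during demethylation, and the hydroxy keto acid may be lost on work-up as a lactol mixture. The fallback accepts the cyclisation as a temporary ring and sets out from keto acid 14. Heating in acetic anhydride should give 6,8-dimethoxy-3-pentylisocoumarin F3. BCl3 in CH2Cl2 cleaves the peri methyl ether by chelation to give 8-hydroxy-6-methoxy-3-pentylisocoumarin F4. Aqueous KOH in ethanol opens the enol lactone, and careful acidification returns to 15.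

Further compounds
F1 | step 17 | 2,4-bis(benzyloxy)-5-{2-(benzyloxycarbonyl)-5-methoxy-3-[(2-pentyl-1,3-dioxolan-2-yl)methyl]phenoxy}-6-[(6R)-6-hydroxy-2-oxoheptyl]benzoic acid | CCCCCC1(Cc2cc(OC)cc(Oc3c(CC(=O)CCC[C@@H](C)O)c(C(=O)O)c(OCc4ccccc4)cc3OCc3ccccc3)c2C(=O)OCc2ccccc2)OCCO1
F2 | step 14 | {2-(benzyloxycarbonyl)-5-methoxy-3-[(2-pentyl-1,3-dioxolan-2-yl)methyl]phenyl}boronic acid | CCCCCC1(Cc2cc(OC)cc(B(O)O)c2C(=O)OCc2ccccc2)OCCO1
F3 | step 10 | 6,8-dimethoxy-3-pentyl-1H-isochromen-1-one | CCCCCc1cc2cc(OC)cc(OC)c2c(=O)o1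
F4 | step 10 | 8-hydroxy-6-methoxy-3-pentyl-1H-isochromen-1-one | CCCCCc1cc2cc(OC)cc(O)c2c(=O)o1
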